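## The problem

Target 30 is a 15-nor-eudesmane (eudesmane numbering throughout; β is the face of the C10 methyl). It is a trans-decalin. Ring A (C1–C5, C10) holds the 1β-carbinol and the C4 ketone. Ring B (C5–C10) holds the 6α-hydroxyl, the 7β-acrylate unit and the 8α-acyloxy group.

- **Stereocentres.** Six must be set (C1, C5, C6, C7, C8, C10). Every substituent except the angular methyl is equatorial. Kinetic axial attack (epoxide opening, conjugate addition) therefore tends to give the wrong epimer, while syn additions from the α face give the right one.
- **Control.** C10 and C5 have to be made together. C5 cannot safely be repaired later because it lies between the C4 carbonyl and the C6 oxygen. Once C10 exists, its axial methyl shields the β face and can control C6, C7, C8 and C1.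
- **Fragile groups.** These are the aldol unit C4–C5–C6 (dehydration, retro-aldol, epimerisation), two acrylate esters that accept nucleophiles, hydrides and radicals, and the 6-hydroxyl/C12 ester pair, which can close to a γ-lactone.
- **Differentiation.** Only one of three secondary hydroxyls is acylated, so the oxygens on C1, C6 and C8 must appear at different times or under different masks.
- **Enabling feature.** In ring A the C1 and C4 oxygens are 1,4-related across C2–C3. C1 can enolise only towards C2 because C10 is quaternary, and C4 is a C5 carboxyl carbon plus one methylene. C2 and C3 can therefore be the terminal carbons of two regiodefined enol ethers on neighbouring ring B carbons.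

## Retrosynthesis

**Unmasking and the C12 oxidation level (30 ⇒ 29 ⇒ 28 ⇒ 26 ⇒ 25 ⇒ 24).** No skeletal bond is cut.
- 30 comes from its tris-TBS ether 29 with buffered fluoride. Base would endanger the aldol unit, and strong acid would endanger the 6-hydroxy ester.
- An acrylate on C7 cannot pass through hydride, borane or titanium carbene chemistry. It is therefore traced through acid 28 and allylic alcohol 26 to the isopropenyl group of 25, and that to the dimethylcarbinol of 24.
- The carbinol was preferred to a masked acetyl group because it adds no stereocentre. It was preferred to a free isopropenyl group because it does not compete for borane.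
- The forward steps must dehydrate only towards a methyl group and oxidise only the one electron-rich alkene.

**C8–O acyl bond (24 ⇒ 19 + 22).**
- The cut gives keto diol 19 and the silyl-protected acid 22.
- It is placed before the dehydration because in 19 the only rival of the C8 hydroxyl is a tertiary alcohol, so no extra protecting group is needed. Placed later, C8 and C11 would have to be unmasked separately.
- 19 lacks the whole Michael-acceptor side chain.
- The esterification must cope with a secondary alcohol beside a branched carbon.

**C6–O, C7–H and C1–H bonds (19 ⇒ 18 ⇒ 17 ⇒ 15).**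
- O6 and H7 are cis (both α). Syn hydroboration of a C6=C7 alkene from the α face is the one kinetic process that gives both an equatorial C6 oxygen and an equatorial side chain. A C6 ketone reduction or an epoxide opening would lead to the wrong epimers.
- The same borane reduces the C1 ketone. The C1 and C6 hydroxyls are therefore formed together (17) and share one protection step (18).
- 15 has three stereocentres fewer.
- The reaction must come from the α face and spare the ketal.

**C8–O bond (15 ⇒ 14 ⇒ 13 ⇒ 12).**
- Ene-type allylic oxidation of 12 was rejected. On the open α face the aligned allylic hydrogen is 9α-H, which leads to a C7 tertiary alcohol.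
- Epoxidation followed by homolytic opening separates the two demands. The angular methyl chooses the face, and the stability of the C7 radical chooses the regiochemistry.
- Oxygenating ring B before ring A exists was also weighed and dropped, for four reasons:
  - Borane would reduce the methyl ketone.
  - A C1 carbinol beside the C4 ester lactonises.
  - The monocycle offers weaker facial bias.
  - The C4 ketal would have to form peri to a C6 silyl ether.
- 12 has only two stereocentres.

**C2–C3 bond, ring A (12 ⇒ 11).**
- Cuts at C1–C2 or C3–C4 would call for acyl anion equivalents. Cuts at C4–C5 or C1–C10 would form bonds at crowded ring carbons.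
- C2 and C3 are both natural nucleophiles. One-electron oxidation of one partner removes the polarity mismatch.
- 11 is monocyclic, and each arm is a one-step derivative of a ketone or an ester.
- The forward reaction must join only the terminal carbons, ignore C7=C8, and release C1 as a ketone and C4 as a ketal.

**One-carbon units C3 and C2 (11 ⇒ 10 ⇒ 9 ⇒ 8 ⇒ 7).**
- C3=C4 is cut by ester methylenation (11 ⇒ 10). The silyl enol ether goes back to ketone 9. C1–C2 is cut by methyl addition and oxidation (9 ⇒ 8 ⇒ 7).
- The order is fixed. The ketone must be masked as its enol ether before the titanium carbene arrives, or it would be methylenated first.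
- 7 carries both arms as simple carbonyl groups of different reactivity.

**C5–C6 and C9–C10 bonds, ring B (7 ⇒ 4 + 6).**
- A Diels–Alder cut with C5=C10 as the dienophile was chosen over one with C9=C10.
- The E geometry of enal ester 6 is translated without ambiguity into the trans C5/C10 arms.
- Diene 4 has unsubstituted termini, so there is no endo/exo or E/Z issue.
- Two achiral fragments replace a ring with a quaternary centre.
- The reaction must be para-selective with respect to the formyl group and enantioselective.

**Building blocks (4 ⇒ 2 + 3, 2 ⇒ 1; 6 ⇒ 5; 22 ⇒ 21 ⇒ 20).**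
- The diene comes from ethylene 3 and silyl ether 2 of alkynol 1 by enyne metathesis.
- The dienophile comes from senecioate 5 by allylic oxidation.
- The acid comes from hydroxymethyl acrylate 20.
- All of these are commercial or one step from commercial material.

## Roads not taken

**Alternative 1:** The cut is C5–C10, which unfolds both rings into the ten-membered epoxy allylsilane A1.
- *Forward step.* BF3·OEt2 would open the 1,10-epoxide at tertiary C10 while the C4–C5 allylsilane attacks through C5, giving the 1β-hydroxy-4(15)-methylene trans-eudesmane A2.
- *Merits.* One step makes two rings, fixes C5 and C10, passes the epoxide configuration on to C1, and carries the finished acrylate and a differentiated C6/C8 pair. In stereocentres per key step it is clearly ahead of the chosen plan, whose ring closure creates none.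
- *Weak points.*
  - A1 needs a medium-ring closure with an E-trisubstituted alkene, a face-selective epoxidation without rigid control, an allylsilane and three contiguous stereocentres.
  - The crowded C6–C8 segment may favour conformers that fold to other fusion modes.
  - The Lewis acid meets a PMB ether and an acrylate.
  - A2 holds one carbon too many, so its methylene must be cleaved beside another 1,1-disubstituted alkene.
- *Comparison.* The chosen plan sets against this a precursor reached in eight steps of predictable selectivity, and a C4 carbonyl that appears with the right carbon count and already masked.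

**Alternative 2:** The cut is C6–C7, giving aldehyde A3. This is a complete ring A whose C10 arm ends in a (Z)-2-(bromomethyl)enoate.
- *Forward step.* CrCl2 (divalent chromium) would form the allylchromium species, which adds through C7 to the C6 aldehyde and closes ring B as A4.
- *Merits.* The method is mild and chemoselective. It makes C6, C7 and the exocyclic methylene ester in the ring-forming step, so the four-step sequence from carbinol to acrylate (steps 19–22) would vanish. In this respect it is better.
- *Weak points.*
  - The C6/C7 configuration depends on a cyclic transition state constrained by the forming ring, and the all-equatorial outcome is not assured.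
  - The new alkoxide sits γ to the ester, so lactonisation would tie up exactly the hydroxyl and the ester that must stay free.
  - The C5 aldehyde can epimerise.
  - A3 needs C1, C5 and C10 plus an acyclic C8 centre built separately.
- *Comparison.* The chosen plan fixes C6/C7 by the mechanism of a syn addition, at the price of a longer end game.

**Alternative 3:** The cut is C9–C10, giving seco acid A5. This is a ring A enone bearing the C6–C9 chain.
- *Forward step.* Photocatalytic oxidation of the carboxylate (organic photocatalyst, Cs2CO3, visible light) releases CO2. The C9 radical adds to C10 in a 6-endo closure, and the C5 radical is reduced and protonated to give A6.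
- *Merits.* The step is redox-neutral and very mild, and it forges the quaternary carbon without organometallics. A6 emerges with a free C8 hydroxyl and a free C4 ketone, which would spare steps 12 and 15 of the chosen plan.
- *Weak points.*
  - A primary radical must add to the fully substituted β-carbon of a tetrasubstituted enone, so hydrogen abstraction and premature reduction compete.
  - C10 and C5 are both set by remote control from a flexible chain.
  - The C5 enolate formed in basic medium can expel the C6 silyloxy group.
  - The C6–C8 triad needs acyclic stereocontrol.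
- *Comparison.* The chosen plan sets C5 and C10 concertedly from an alkene geometry and adds the triad on a rigid decalin.

Key step: step 9

Assumption: the sense of induction in step 4 follows the formyl C–H···O model for 2-substituted enals with the (S)-prolinol-derived catalyst; if the adduct proved antipodal, the equally available (R)-catalyst would be used.

## Steps

Step 1
Reactants: 1 2-methylbut-3-yn-2-ol
Product: 2 triethyl[(2-methylbut-3-yn-2-yl)oxy]silane
Conditions: TESCl, imidazole, DMAP (cat.), DMF, rt
Reagents that add atoms: chlorotriethylsilane CC[Si](Cl)(CC)CC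
Why: Routine silylation of a tertiary propargylic alcohol that is open on the alkyne side; the TES ether keeps the later allylic carbinol from binding to, or being ionised by, the acid catalyst of step 4.

Step 2
Reactants: 2 triethyl[(2-methylbut-3-yn-2-yl)oxy]silane; 3 ethylene
Product: 4 2-[2-(triethylsilyloxy)propan-2-yl]buta-1,3-diene
Conditions: second-generation Grubbs catalyst (5 mol %), ethylene (balloon), CH2Cl2, rt to 40 °C
Reagents that add atoms: none
Why: Cross enyne metathesis with ethylene converts a terminal alkyne into a 2-substituted butadiene with no E/Z issue. Propargylic silyl ethers are good substrates, and the bulky 2-substituent favours the s-cis form needed next.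

Step 3
Reactants: 5 methyl 3-methylbut-2-enoate
Product: 6 methyl (2E)-3-methyl-4-oxobut-2-enoate
Conditions: SeO2, 1,4-dioxane, reflux
Reagents that add atoms: selenium dioxide O=[Se]=O
Why: Allylic oxidation by SeO2 (ene reaction, then [2,3]-shift) attacks the methyl group trans to the ester, so the E enal forms.

Step 4
Reactants: 4 2-[2-(triethylsilyloxy)propan-2-yl]buta-1,3-diene; 6 methyl (2E)-3-methyl-4-oxobut-2-enoate
Product: 7 methyl 6-formyl-6-methyl-3-[2-(triethylsilyloxy)propan-2-yl]cyclohex-3-ene-1-carboxylate, ester and formyl trans (5α-H, 10β-CH3, C7=C8)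
Conditions: (S)-3,3-diphenyl-1-(2-methylphenyl)tetrahydro-1H,3H-pyrrolo[1,2-c][1,3,2]oxazaborole activated with Tf2NH (15 mol %), CH2Cl2, −78 to −40 °C
Reagents that add atoms: none
Why: Catalytic asymmetric Diels–Alder reaction of a 2-substituted enal. The boron cation binds the formyl oxygen, so C5 (β to CHO) becomes the most electrophilic carbon and bonds to the more nucleophilic diene terminus C6; this places the side chain para to C10, and sterics point the same way. Suprafacial addition turns the E alkene into the trans C5/C10 arms, the catalyst face sets the absolute configuration, and the unsubstituted diene termini remove any endo/exo question.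

Step 5
Reactants: 7 Diels–Alder adduct
Product: 8 methyl 6-(1-hydroxyethyl)-6-methyl-3-[2-(triethylsilyloxy)propan-2-yl]cyclohex-3-ene-1-carboxylate (both C1 epimers)
Conditions: MeMgBr (1.05 equiv), THF, −78 °C; AcOH quench at −78 °C
Reagents that add atoms: methylmagnesium bromide C[Mg]Br
Why: Grignard 1,2-addition. The aldehyde outruns the methyl ester at −78 °C, and the cold acidic quench keeps the alkoxide from lactonising onto C4. The new C1 centre is erased in step 6.

Step 6
Reactants: 8 carbinol
Product: 9 methyl 6-acetyl-6-methyl-3-[2-(triethylsilyloxy)propan-2-yl]cyclohex-3-ene-1-carboxylate (acetyl and ester trans)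
Conditions: Dess–Martin periodinane, NaHCO3, CH2Cl2, 0 °C to rt
Reagents that add atoms: none
Why: Dess–Martin oxidation under buffered, non-basic conditions gives the methyl ketone without touching C5–H, the alkene or the silyl ether.

Step 7
Reactants: 9 keto ester
Product: 10 C1 tert-butyldimethylsilyl enol ether of 9
Conditions: TBSOTf, Et3N, CH2Cl2, 0 °C
Reagents that add atoms: tert-butyldimethylsilyl triflate CC(C)(C)[Si](C)(C)OS(=O)(=O)C(F)(F)F
Why: Soft enolisation with silyl triflate and amine. C1 has α-hydrogens only on C2, so a single terminal enol ether can form, and an ester is not enolised under these conditions.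

Step 8
Reactants: 10 silyl enol ether ester
Product: 11 ring B bis(enol ether): C10 arm C(OTBS)=CH2, C5 arm C(OMe)=CH2, arms trans
Conditions: Cp2TiMe2 (3 equiv), toluene, 75 °C, dark
Reagents that add atoms: dimethyltitanocene C[Ti+2]C.c1cc[cH-]c1.c1cc[cH-]c1
Why: Petasis methylenation. Thermally formed Cp2Ti=CH2 converts the ester carbonyl into the methyl enol ether through an oxatitanacyclobutane. The reagent is non-acidic and leaves silyl enol ethers and unactivated alkenes alone. The ketone had to be masked first because it would be methylenated faster than the ester.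

Step 9
Reactants: 11 ring B bis(enol ether)
Product: 12 (5αH,10β-methyl)-4,4-dimethoxy-11-(triethylsilyloxy)-15-noreudesm-7-en-1-one (trans-decalin)
Conditions: reticulated vitreous carbon anode, Pt cathode, undivided cell, LiClO4 (0.1 M), MeOH–CH2Cl2 1:4, 2,6-lutidine, constant current, 2.2 F/mol, rt
Reagents that add atoms: methanol CO
Why: Anodic removal of one electron from the more easily oxidised silyl enol ether gives a radical cation whose unhindered terminus C2 is attacked by C3, the nucleophilic terminus of the methyl enol ether; if the methyl enol ether were oxidised first, the same bond would form. The C4 oxocarbenium ion is trapped by methanol as the dimethyl ketal, the α-silyloxy radical at C1 loses a second electron, and methanol removes the silyl group to leave the C1 ketone (two faradays per mole, hydrogen at the cathode). The closest known reaction type is the intramolecular anodic olefin coupling of enol ethers, the electrochemical counterpart of oxidative enolate coupling to 1,4-dicarbonyl compounds. Ring A closes as a six-membered ring, 6-endo with respect to both alkenes because C1 and C4 both end up inside the ring; the trans-diequatorial arms on C10 and C5 hold C2 and C3 gauche and within bonding distance and map directly onto the trans-decalin. No stereocentre is created: C4 carries two identical methoxy groups, and C5 and C10 are untouched under the buffered, non-basic conditions. The step needs tail-to-tail regiochemistry, secured because only bonding at the terminal carbons leaves an oxygen-stabilised radical and cation, and it needs chemoselectivity over C7=C8, whose oxidation potential is much higher and whose attack on C2 would require a diaxial conformer and a bridged ring. It also needs C1 and C4 to emerge differentiated, which follows from the two oxygen substituents: silicon is lost and methyl is kept. 2,6-Lutidine scavenges the acid formed at the anode so that neither enol ether is solvolysed before it is oxidised.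

Step 10
Reactants: 12 decalin ketone ketal
Product: 13 7α,8α-epoxide of 12
Conditions: mCPBA, NaHCO3, CH2Cl2, 0 °C
Reagents that add atoms: 3-chloroperbenzoic acid OOC(=O)c1cccc(Cl)c1
Why: Peracid epoxidation of the only electron-rich alkene. The axial C10 methyl, 1,3 to C8, blocks the β face of the rigid trans-decalin, so the α-epoxide is expected and sets C8. The buffer protects the ketal, and the hindered C1 ketone is too slow for Baeyer–Villiger oxidation at 0 °C.

Step 11
Reactants: 13 7α,8α-epoxide
Product: 14 8α-hydroxy-4,4-dimethoxy-11-(triethylsilyloxy)-15-noreudesm-6-en-1-one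
Conditions: Cp2TiCl2 (2.5 equiv), Mn dust, THF, rt, degassed; aq. NaHCO3 work-up
Reagents that add atoms: none
Why: Cp2TiCl (trivalent titanium) opens the epoxide homolytically at C7–O to the tertiary radical, and a second Cp2TiCl removes the only β-hydrogen available, axial 6β-H; this is reductive epoxide opening followed by mixed disproportionation to the allylic alcohol. The C8–O bond is never broken, so the 8α configuration is kept. The neutral medium spares ketone and ketal and avoids base-induced syn elimination, for which no properly aligned 6α-H exists.

Step 12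
Reactants: 14 allylic alcohol
Product: 15 8α-triethylsilyl ether of 14
Conditions: TESCl, imidazole, DMAP, DMF, rt to 40 °C
Reagents that add atoms: chlorotriethylsilane CC[Si](Cl)(CC)CC
Why: Routine silylation. This temporary mask has the same lability as the C11 ether, so both can leave in one later step.

Step 13
Reactants: 15 bis-TES enone-free ketone
Product: 17 1β,6α-dihydroxy-4,4-dimethoxy-8α,11-bis(triethylsilyloxy)-15-noreudesmane (7α-H), via organoborane 16 (not isolated)
Conditions: BH3·THF (5 equiv), THF, 0 °C to rt; then NaOH, H2O2, 0 °C
Reagents that add atoms: hydrogen peroxide OO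
Why: Borane first reduces the C1 ketone by axial attack from the α face (the equatorial path is blocked by the adjacent C10 methyl) to the equatorial 1β-alcohol, then hydroborates the trisubstituted alkene with boron on the less substituted C6. Syn addition from the α face, opposite the angular methyl, puts boron on C6 and hydrogen on C7 both α. Oxidation with retention then gives 6α-OH and an equatorial C7 side chain.

Step 14
Reactants: 17 1β,6α-diol
Product: 18 1β,6α-bis(tert-butyldimethylsilyl) ether of 17
Conditions: TBSOTf, 2,6-lutidine, CH2Cl2, 0 °C to rt
Reagents that add atoms: tert-butyldimethylsilyl triflate CC(C)(C)[Si](C)(C)OS(=O)(=O)C(F)(F)F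
Why: Silyl triflate with a hindered pyridine base silylates even crowded secondary alcohols. Ketals, unlike aldehyde acetals, generally survive this reagent pair at 0 °C.

Step 15
Reactants: 18 fully protected decalin
Product: 19 8α,11-dihydroxy-1β,6α-bis(tert-butyldimethylsilyloxy)-15-noreudesman-4-one
Conditions: AcOH–THF–H2O 3:1:1, rt to 40 °C
Reagents that add atoms: water O
Why: Acid hydrolysis follows lability (dimethyl ketal, then TES, then hindered secondary TBS far behind), so ketal and both TES ethers leave while C1 and C6 stay masked. Releasing the ketone here also ends the peri strain with C6 and avoids uncontrolled ketal loss in the later aqueous oxidations.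

Step 16
Reactants: 20 ethyl 2-(hydroxymethyl)acrylate
Product: 21 ethyl 2-[(tert-butyldimethylsilyloxy)methyl]acrylate
Conditions: TBSCl, imidazole, CH2Cl2, rt
Reagents that add atoms: tert-butyldimethylsilyl chloride CC(C)(C)[Si](C)(C)Cl
Why: Routine protection of a primary allylic alcohol; the TBS group leaves with the others in step 23.

Step 17
Reactants: 21 silylated acrylate
Product: 22 2-[(tert-butyldimethylsilyloxy)methyl]acrylic acid
Conditions: LiOH, THF–H2O, 0 °C to rt; then 1 M HCl to pH 4
Reagents that add atoms: lithium hydroxide [Li+].[OH-]
Why: Saponification of an unhindered ethyl ester; the 2-substituent slows conjugate addition of hydroxide, and the primary TBS ether survives cold LiOH.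

Step 18
Reactants: 19 keto diol; 22 protected acid
Product: 24 8α-{2-[(tert-butyldimethylsilyloxy)methyl]acryloyloxy}-11-hydroxy-1β,6α-bis(tert-butyldimethylsilyloxy)-15-noreudesman-4-one, via mixed anhydride 23 (not isolated)
Conditions: 2,4,6-trichlorobenzoyl chloride, Et3N, toluene, rt; then 19, DMAP, rt to 40 °C
Reagents that add atoms: none
Why: Yamaguchi esterification, suited to hindered secondary alcohols. The tertiary C11 hydroxyl does not compete, and the C8–O bond is not broken, so the configuration is kept.

Step 19
Reactants: 24 ester carbinol
Product: 25 isopropenyl compound (eudesm-11-ene) with the groups of 24 otherwise unchanged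
Conditions: methyl N-(triethylammoniosulfonyl)carbamate (Burgess reagent), toluene, 60 °C
Reagents that add atoms: none
Why: Burgess dehydration (syn elimination of a sulfamate). Loss of H7 would give a tetrasubstituted alkene with severe A(1,3) strain to the equatorial C6 and C8 oxygens, so a methyl hydrogen is lost. The neutral conditions spare the β-silyloxy ketone and the acrylate.

Step 20
Reactants: 25 isopropenyl compound
Product: 26 12-hydroxy-eudesm-11(13)-ene derivative (C7 side chain C(=CH2)CH2OH)
Conditions: SeO2 (0.5 equiv), t-BuOOH, CH2Cl2, rt
Reagents that add atoms: tert-butyl hydroperoxide CC(C)(C)OO; selenium dioxide O=[Se]=O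
Why: SeO2-catalysed allylic hydroxylation (ene reaction, then [2,3]-shift) of the only electron-rich alkene. The methyl group reacts because H7 is shielded, and the acrylate is inert. Any enal formed lies on the path of step 21.

Step 21
Reactants: 26 allylic alcohol
Product: 28 eudesm-11(13)-en-12-oic acid derivative, via enal 27 (not isolated)
Conditions: TEMPO (cat.), NaClO2, NaOCl (cat.), MeCN–phosphate buffer pH 6.7, 35 °C
Reagents that add atoms: sodium chlorite [Na+].[O-]Cl=O
Why: The oxoammonium salt oxidises the primary allylic alcohol to the enal, and chlorite takes this to the acid in the same flask. The near-neutral medium tolerates TBS ethers, the ketone and both electron-poor alkenes.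

Step 22
Reactants: 28 acrylic acid
Product: 29 methyl ester, tris-TBS ether of the target
Conditions: TMSCHN2, toluene–MeOH 4:1, 0 °C
Reagents that add atoms: (trimethylsilyl)diazomethane C[Si](C)(C)C=[N+]=[N-]
Why: Base-free methylation by the diazoalkane. Proton transfer and alkylation at 0 °C are much faster than dipolar cycloaddition to the 2-substituted acrylates.

Step 23
Reactants: 29 tris-TBS ether
Product: 30 methyl 1β,6α-dihydroxy-8α-[2-(hydroxymethyl)acryloyloxy]-4-oxo-15-noreudesm-11(13)-en-12-oate (target)
Conditions: HF·pyridine, pyridine, THF, 0 °C to rt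
Reagents that add atoms: none
Why: Fluoride-driven cleavage of the three TBS ethers. The buffered medium avoids base (retro-aldol, elimination, acyl migration) and strong acid (lactonisation of the 6-hydroxyl onto the C12 ester), and no stereocentre is touched.

## Compound list

1 | 2-methylbut-3-yn-2-ol | CC(C)(O)C#C | starting material
2 | triethyl[(2-methylbut-3-yn-2-yl)oxy]silane | CC[Si](CC)(CC)OC(C)(C)C#C | intermediate
3 | ethylene | C=C | starting material
4 | 2-[2-(triethylsilyloxy)propan-2-yl]buta-1,3-diene | C=CC(=C)C(C)(C)O[Si](CC)(CC)CC | intermediate
5 | methyl 3-methylbut-2-enoate | COC(=O)C=C(C)C | starting material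
6 | methyl (2E)-3-methyl-4-oxobut-2-enoate | COC(=O)/C=C(C)/C=O | intermediate
7 | Diels–Alder adduct, formyl and ester trans (5α-H, 10β-CH3, C7=C8) | O=C[C@]1(C)CC=C(C(C)(C)O[Si](CC)(CC)CC)C[C@H]1C(=O)OC | intermediate
8 | C1 carbinol (both C1 epimers) | CC(O)[C@]1(C)CC=C(C(C)(C)O[Si](CC)(CC)CC)C[C@H]1C(=O)OC | intermediate
9 | keto ester | CC(=O)[C@]1(C)CC=C(C(C)(C)O[Si](CC)(CC)CC)C[C@H]1C(=O)OC | intermediate
10 | C1 TBS enol ether ester | C=C(O[Si](C)(C)C(C)(C)C)[C@]1(C)CC=C(C(C)(C)O[Si](CC)(CC)CC)C[C@H]1C(=O)OC | intermediate
11 | ring B bis(enol ether), key-step precursor | C=C(O[Si](C)(C)C(C)(C)C)[C@]1(C)CC=C(C(C)(C)O[Si](CC)(CC)CC)C[C@H]1C(=C)OC | intermediate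
12 | trans-decalin 1-ketone 4-dimethyl ketal, key-step product | CC[Si](CC)(CC)OC(C)(C)C1=CC[C@@]2(C)C(=O)CCC(OC)(OC)[C@@H]2C1 | intermediate
13 | 7α,8α-epoxide | CC[Si](CC)(CC)OC(C)(C)[C@]12O[C@H]1C[C@@]3(C)C(=O)CCC(OC)(OC)[C@@H]3C2 | intermediate
14 | 8α-hydroxy-6-ene | O[C@H]1C[C@@]2(C)C(=O)CCC(OC)(OC)[C@@H]2C=C1C(C)(C)O[Si](CC)(CC)CC | intermediate
15 | 8α-TES ether of 14 | CC[Si](CC)(CC)O[C@H]1C[C@@]2(C)C(=O)CCC(OC)(OC)[C@@H]2C=C1C(C)(C)O[Si](CC)(CC)CC | intermediate
16 | 6α-boryl 1β-boryloxy adduct (not isolated) | CC[Si](CC)(CC)O[C@H]1C[C@@]2(C)[C@H](OB)CCC(OC)(OC)[C@@H]2[C@@H](B)[C@@H]1C(C)(C)O[Si](CC)(CC)CC | intermediate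
17 | 1β,6α-diol | CC[Si](CC)(CC)O[C@H]1C[C@@]2(C)[C@H](O)CCC(OC)(OC)[C@@H]2[C@@H](O)[C@@H]1C(C)(C)O[Si](CC)(CC)CC | intermediate
18 | 1β,6α-bis-TBS ether | CC[Si](CC)(CC)O[C@H]1C[C@@]2(C)[C@H](O[Si](C)(C)C(C)(C)C)CCC(OC)(OC)[C@@H]2[C@@H](O[Si](C)(C)C(C)(C)C)[C@@H]1C(C)(C)O[Si](CC)(CC)CC | intermediate
19 | 4-keto 8α,11-diol | O[C@H]1C[C@@]2(C)[C@H](O[Si](C)(C)C(C)(C)C)CCC(=O)[C@@H]2[C@@H](O[Si](C)(C)C(C)(C)C)[C@@H]1C(C)(C)O | intermediate
20 | ethyl 2-(hydroxymethyl)acrylate | C=C(CO)C(=O)OCC | starting material
21 | ethyl 2-[(tert-butyldimethylsilyloxy)methyl]acrylate | C=C(CO[Si](C)(C)C(C)(C)C)C(=O)OCC | intermediate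
22 | 2-[(tert-butyldimethylsilyloxy)methyl]acrylic acid | C=C(CO[Si](C)(C)C(C)(C)C)C(=O)O | intermediate
23 | mixed 2,4,6-trichlorobenzoic anhydride of 22 (not isolated) | C=C(CO[Si](C)(C)C(C)(C)C)C(=O)OC(=O)c1c(Cl)cc(Cl)cc1Cl | intermediate
24 | 8α-ester 11-carbinol | C=C(CO[Si](C)(C)C(C)(C)C)C(=O)O[C@H]1C[C@@]2(C)[C@H](O[Si](C)(C)C(C)(C)C)CCC(=O)[C@@H]2[C@@H](O[Si](C)(C)C(C)(C)C)[C@@H]1C(C)(C)O | intermediate
25 | isopropenyl compound | C=C(CO[Si](C)(C)C(C)(C)C)C(=O)O[C@H]1C[C@@]2(C)[C@H](O[Si](C)(C)C(C)(C)C)CCC(=O)[C@@H]2[C@@H](O[Si](C)(C)C(C)(C)C)[C@@H]1C(C)=C | intermediate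
26 | C12 allylic alcohol | C=C(CO[Si](C)(C)C(C)(C)C)C(=O)O[C@H]1C[C@@]2(C)[C@H](O[Si](C)(C)C(C)(C)C)CCC(=O)[C@@H]2[C@@H](O[Si](C)(C)C(C)(C)C)[C@@H]1C(=C)CO | intermediate
27 | C12 enal (not isolated) | C=C(CO[Si](C)(C)C(C)(C)C)C(=O)O[C@H]1C[C@@]2(C)[C@H](O[Si](C)(C)C(C)(C)C)CCC(=O)[C@@H]2[C@@H](O[Si](C)(C)C(C)(C)C)[C@@H]1C(=C)C=O | intermediate
28 | C12 acid | C=C(CO[Si](C)(C)C(C)(C)C)C(=O)O[C@H]1C[C@@]2(C)[C@H](O[Si](C)(C)C(C)(C)C)CCC(=O)[C@@H]2[C@@H](O[Si](C)(C)C(C)(C)C)[C@@H]1C(=C)C(=O)O | intermediate
29 | tris-TBS ether of the target | C=C(CO[Si](C)(C)C(C)(C)C)C(=O)O[C@H]1C[C@@]2(C)[C@H](O[Si](C)(C)C(C)(C)C)CCC(=O)[C@@H]2[C@@H](O[Si](C)(C)C(C)(C)C)[C@@H]1C(=C)C(=O)OC | intermediate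
30 | CNP0144895.1 | C=C(CO)C(=O)O[C@H]1C[C@@]2(C)[C@H](O)CCC(=O)[C@@H]2[C@@H](O)[C@@H]1C(=C)C(=O)OC | target

## Step count and least certain steps

Total: 23 steps. Longest linear sequence: 20 steps (1, 2, 4–15, 18–23).

**Step 9 (key step).**
- *What may go wrong.* The enol ethers may be solvolysed by methanol and anodic acid before they are oxidised. The radical cation may be captured by methanol faster than the doubly endo closure occurs. The reason is that the closure places both oxygenated carbons inside the ring, a less common geometry than exocyclic acetal formation.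
- *Fallback.* It sets out from 11 and returns at 12.
  - Brief treatment with dilute HCl in THF at 0 °C hydrolyses both enol ethers to the trans diacetyl compound F1.
  - Double kinetic deprotonation with LDA at −78 °C and oxidation with CuCl2 (divalent copper) in DMF couples the two methyl termini (oxidative enolate coupling) to the decalin-1,4-dione F2.
  - HC(OMe)3, MeOH and PPTS then ketalise the less hindered C4 carbonyl in preference to the neopentyl C1 carbonyl, giving 12.

**Step 4.**
- *What may go wrong.* Regio- and enantioselectivity may erode because the ester is a second activating group. The strong acid may ionise the tertiary allylic silyl ether.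
- *Fallback.* It sets out from 4 and 6 and returns at 7.
  - Heating the two components in toluene without acid gives the racemic trans adduct, that is 7 together with its mirror-image adduct F3.
  - Condensation with (1R,2R)-N,N′-dimethyl-1,2-diphenylethane-1,2-diamine gives the imidazolidine of 7 F4 and the diastereomeric imidazolidine F5, which are separated by chromatography.
  - Mild aqueous acid then releases enantiopure 7 from F4.

**Step 11.**
- *What may go wrong.* The crowded C7 radical may be quenched by hydrogen abstraction from THF. It may also undergo further reduction followed by loss of the C11 silyloxy group, instead of loss of 6β-H. The allylic strain between the C8 oxygen and the side chain in the product slows the desired path.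
- *Fallback.* It sets out from 12 and returns at 15.
  - OsO4 with NMO dihydroxylates the α face to the 7α,8α-diol F6.
  - TESCl silylates only the secondary hydroxyl to give the 8-TES ether F7.
  - SOCl2–pyridine eliminates the axial tertiary 7α-hydroxyl with the antiperiplanar 6β-H, giving 15.

**Step 13.**
- *What may go wrong.* Hydroboration of the alkene flanked by the tertiary side chain may be slow. This would leave time for reductive cleavage of the ketal by borane.
- *Fallback.* It sets out from 14 and returns at 17.
  - VO(acac)2 with t-BuOOH epoxidises syn to the 8α-hydroxyl to give the 6α,7α-epoxy alcohol F8.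
  - TESCl gives its silyl ether F9.
  - Cp2TiCl with 1,4-cyclohexadiene opens the epoxide at C7 and delivers hydrogen to the radical, with the bulky side chain settling equatorial, to give the 6α-hydroxy 1-ketone F10.
  - NaBH4 then reduces C1 from the α face to 17.

**Step 14.**
- *What may go wrong.* Silylation of the C6 hydroxyl may be incomplete, because it is wedged between the side chain and the peri ketal. The ketal may collapse to an enol ether under the silyl triflate.
- *Fallback.* It sets out from 17 and returns at 19.
  - Wet silica with oxalic acid removes only the very labile dimethyl ketal, giving the 4-keto diol F11, in which the peri strain is gone.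
  - TBSOTf with 2,6-lutidine gives the bis-TBS ketone F12.
  - AcOH–THF–H2O then removes the two TES ethers to reach 19.

## Further compounds

F1 | step 9 | trans-1,2-diacetyl compound (C1 and C4 methyl ketones) | CC(=O)[C@]1(C)CC=C(C(C)(C)O[Si](CC)(CC)CC)C[C@H]1C(C)=O
F2 | step 9 | trans-decalin-1,4-dione | CC[Si](CC)(CC)OC(C)(C)C1=CC[C@@]2(C)C(=O)CCC(=O)[C@@H]2C1
F3 | step 4 | mirror image of 7 | O=C[C@@]1(C)CC=C(C(C)(C)O[Si](CC)(CC)CC)C[C@@H]1C(=O)OC
F4 | step 4 | imidazolidine of 7 with the (R,R)-diamine | CN1[C@H](c2ccccc2)[C@@H](c2ccccc2)N(C)C1[C@]3(C)CC=C(C(C)(C)O[Si](CC)(CC)CC)C[C@H]3C(=O)OC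
F5 | step 4 | imidazolidine of F3 with the (R,R)-diamine | CN1[C@H](c2ccccc2)[C@@H](c2ccccc2)N(C)C1[C@@]3(C)CC=C(C(C)(C)O[Si](CC)(CC)CC)C[C@@H]3C(=O)OC
F6 | step 11 | 7α,8α-diol | O[C@H]1C[C@@]2(C)C(=O)CCC(OC)(OC)[C@@H]2C[C@]1(O)C(C)(C)O[Si](CC)(CC)CC
F7 | step 11 | 8α-TES ether of the 7α,8α-diol | CC[Si](CC)(CC)O[C@H]1C[C@@]2(C)C(=O)CCC(OC)(OC)[C@@H]2C[C@]1(O)C(C)(C)O[Si](CC)(CC)CC
F8 | step 13 | 6α,7α-epoxy 8α-alcohol | O[C@H]1C[C@@]2(C)C(=O)CCC(OC)(OC)[C@@H]2[C@H]3O[C@@]13C(C)(C)O[Si](CC)(CC)CC
F9 | step 13 | 8α-TES ether of the epoxy alcohol | CC[Si](CC)(CC)O[C@H]1C[C@@]2(C)C(=O)CCC(OC)(OC)[C@@H]2[C@H]3O[C@@]13C(C)(C)O[Si](CC)(CC)CC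
F10 | step 13 | 6α-hydroxy 1-ketone (7α-H) | CC[Si](CC)(CC)O[C@H]1C[C@@]2(C)C(=O)CCC(OC)(OC)[C@@H]2[C@@H](O)[C@@H]1C(C)(C)O[Si](CC)(CC)CC
F11 | step 14 | 4-keto 1β,6α-diol bis-TES ether | CC[Si](CC)(CC)O[C@H]1C[C@@]2(C)[C@H](O)CCC(=O)[C@@H]2[C@@H](O)[C@@H]1C(C)(C)O[Si](CC)(CC)CC
F12 | step 14 | 4-keto 1β,6α-bis-TBS 8α,11-bis-TES ether | CC[Si](CC)(CC)O[C@H]1C[C@@]2(C)[C@H](O[Si](C)(C)C(C)(C)C)CCC(=O)[C@@H]2[C@@H](O[Si](C)(C)C(C)(C)C)[C@@H]1C(C)(C)O[Si](CC)(CC)CC
A1 | alternative 1 | ten-membered 1,10-epoxy 4-ene allylsilane (6α-OTBS, 8α-OPMB, C7 acrylate) | COc1ccc(cc1)CO[C@H]2C[C@@]3(C)O[C@@H]3CC/C(C[Si](C)(C)C)=C/[C@@H](O[Si](C)(C)C(C)(C)C)[C@@H]2C(=C)C(=O)OC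
A2 | alternative 1 | 1β-hydroxy-4(15)-methylene trans-eudesmane | COc3ccc(cc3)CO[C@H]1C[C@@]2(C)[C@H](O)CCC(=C)[C@@H]2[C@@H](O[Si](C)(C)C(C)(C)C)[C@@H]1C(=C)C(=O)OC
A3 | alternative 2 | ring A C6 aldehyde with (Z)-2-(bromomethyl)enoate arm | COc1ccc(cc1)CO[C@@H](C[C@@]2(C)[C@H](O[Si](C)(C)C(C)(C)C)CCC3(OCCO3)[C@@H]2C=O)/C=C(\CBr)C(=O)OC
A4 | alternative 2 | trans-decalin 6α-hydroxy acrylate with C4 dioxolane | COc3ccc(cc3)CO[C@H]1C[C@@]2(C)[C@H](O[Si](C)(C)C(C)(C)C)CCC4(OCCO4)[C@@H]2[C@@H](O)[C@@H]1C(=C)C(=O)OC
A5 | alternative 3 | seco acid: ring A enone with C6–C9 chain | OC(=O)C[C@H](O)[C@@H](C(C)=C)[C@H](O[Si](C)(C)C(C)(C)C)C1=C(C)[C@H](O[Si](C)(C)C(C)(C)C)CCC1=O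
A6 | alternative 3 | trans-decalin 4-ketone with free C8 hydroxyl and C7 isopropenyl | O[C@H]1C[C@@]2(C)[C@H](O[Si](C)(C)C(C)(C)C)CCC(=O)[C@@H]2[C@@H](O[Si](C)(C)C(C)(C)C)[C@@H]1C(C)=C
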